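Follow one molecule.

all flasks: second nucleophile 0.456 M

|  | starting material | first nucleophile | temperature | remark | time |
|---|---|---|---|---|---|
| Friday's | 0.38 M | 0.57 M | −5 °C | run made earlier |  |
| Saturday's | 0.53 M | 0.57 M | 6 °C | run made earlier |  |
| Monday's | 0.84 M | 0.57 M | −5 °C | run made earlier |  |
| north-east | 0.38 M (fed, over 80 min) | 0.570 M |  | the addition at −30 °C, then warmed to 0 °C; the feed brings no volume worth counting | 2.0 h |
| west | 0.38 M (fed, over 80 min) | 0.570 M | 0 °C | all else is in the flask from the start; the feed brings no volume worth counting | 2.0 h |
| south-west | 0.38 M | 0.570 M |  | everything together at the start at −30 °C, warmed to 0 °C at 80 min | 2.0 h |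
| north | 0.38 M | 0.570 M | 0 °C | everything together at the start | 2.0 h |

Friday's run (percent of the starting material charged)

| time / min | other capture product / % | target / % |
|---|---|---|
| 10.0 | 15.1 | 2.0 |
| 20.0 | 26.8 | 2.6 |
| 30.0 | 36.4 | 2.1 |
| 60.0 | 54.5 | 1.8 |
| 120 | 72.2 | 2.0 |

Saturday's run (percent of the starting material charged)

| time / h | other capture product / % | target / % |
|---|---|---|
| 0.200 | 33.4 | 1.9 |
| 0.667 | 60.3 | 1.8 |
| 1.00 | 66.2 | 1.7 |
| 1.50 | 71.5 | 1.2 |
| 2.50 | 76.0 | 0.7 |

Monday's run (percent of the starting material charged)

| time / h | other capture product / % | target / % |
|---|---|---|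
| 0.200 | 17.1 | 2.6 |
| 0.667 | 36.1 | 3.7 |
| 1.00 | 43.1 | 4.5 |
| 1.50 | 47.2 | 3.7 |
| 2.50 | 49.8 | 5.0 |

(each reading ± 0.5 percentage points)

- a reading or a percentage of target counts all its forms, free or not

* the flask that comes out highest in amount of other capture product, in percent of the starting material charged, or "all alike" when all lie within 1.5 percentage points (north-east / west / south-west / north / all alike)
* other capture product at the end, in percent of the starting material charged, north-east
* other capture product at the end, in percent of the starting material charged, west
* other capture product at the end, in percent of the starting material charged, south-west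
* other capture product at the end, in percent of the starting material charged, north

What is a molecule of starting material's chance per minute of being taken? I take it as k[second nucleophile], a pseudo-first-order rate while [second nucleophile] stands near its charge.

And k? Friday's first reading has 17.1% gone at 10.0 min. Dividing by the time and the mean [second nucleophile] gives 0.0443 M⁻¹ min⁻¹.

Does it depend on the charge of starting material? Monday's run, with twice Friday's charge at the same temperature, reads 0.0490 M⁻¹ min⁻¹, against Friday's 0.0443 M⁻¹ min⁻¹.

And at 0 °C? Saturday's first reading, 35.3% gone, gives 0.100 M⁻¹ min⁻¹ at 6 °C. Interpolating the logarithm gives 0.0642 M⁻¹ min⁻¹.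

What do you carry to the flasks? The capture number: the excess of second nucleophile over starting material, the limiting reagent of these four flasks, times k, times the warm minutes the average molecule lives. For north that is 0.585. With r the ratio of charges, 0.833, the fraction left is (one minus r) over (e to the number, minus r). So my reckoning has north losing 82.7% of its starting material.

West? A fed molecule arrives on average halfway through the feed and lives 80.0 min, so my reckoning has west losing 74.1%.

The cold flasks, north-east and south-west? Their warm stretch of 40.0 min gives a loss of 56.4% in my reckoning.

Your weak spot? The cold. Extrapolated, k there is 0.006936 M⁻¹ min⁻¹, so the cold stretch is worth 8.65 min at 0 °C, and counted whole it lifts south-west to 61.6%. My reckoning keeps north ahead of these. A second weak spot: Friday's, Saturday's and Monday's runs share 0.456 M, so the dependence on [second nucleophile] is assumed.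

The forecast says: “Other capture product fits simple second-order capture of starting material by the second nucleophile.” It names north highest, with north-east 56.5% (51% to 61%), west 70.5% (66% to 74%), south-west 58% (53% to 63%) and north 80.5% (76% to 84%).

The flasks give north-east 56.2%, west 72.8%, south-west 56.7% and north 79.9%, so north is highest.

    second nucleophile + target → over-reaction product (k = 0.167 M⁻¹ min⁻¹, Ea = 71.0 kJ mol⁻¹)
    second nucleophile + target ⇌ idle adduct, settled at all times (K = 0.880 M⁻¹, ΔH = −26.0 kJ mol⁻¹)
    second nucleophile + intermediate → other capture product (k = 53.4 M⁻¹ min⁻¹, Ea = 45.0 kJ mol⁻¹)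
    starting material ⇌ intermediate (K = 0.00170, k = 0.0944 min⁻¹, Ea = 88.0 kJ mol⁻¹, ΔH = −8.00 kJ mol⁻¹)
    first nucleophile + intermediate → target (k = 7.23 M⁻¹ min⁻¹, Ea = 55.0 kJ mol⁻¹)
    2 first nucleophile → self-condensation product (k = 0.0884 M⁻¹ min⁻¹, Ea = 67.0 kJ mol⁻¹)
    (constants at 0 °C)

The neighbour of north-east with 1.8 M of second nucleophile tries the assumed dependence: its capture number, 3.64, leaves 2.07% of the starting material, while that flask still has 9.9%. North has not come to rest at 2.00 h: 13% of its starting material stands unbound, against 17.3% by the capture number. At ten times the time, other capture product in north reaches 92.7% and starting material 0.00706%. Second nucleophile in north then stands at 16.7% of its charge, and over-reaction product at 7.29%.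

The readings come from a simulation for an exercise, and the scatter is random.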